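C2–C1' is cut last but one, after a final global solvolysis. This gives a C25 cyclohexene fragment whose ring B is unfunctionalised, and a 3,7-dioxygenated chromone with rings A and C already in place.
Enabling feature: C2 is the α-carbon of the O3–C3=C2 enol of ring C and also bears O1, so iodine(III) umpolung makes it an α-keto oxocarbenium ion. C1' is ortho to O2' and para to O4' of ring B, and the two such carbons of this 2-substituted resorcinol are interchanged by rotation about C3–C3'.
Cyclohexene fragment: an exo- and enantioselective Diels–Alder reaction of an acetate-protected 2'-hydroxychalcone with a MOM-protected (E)-1-aryl-3-methylbutadiene sets C3, C4 and C5 at once.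
The chalcone comes from a base-free Claisen–Schmidt condensation, the diene from Suzuki coupling of 2-iodoresorcinol bis-MOM ether with a dienylboronate, and the chromonol from epoxidation and isomerisation of 7-acetoxychromone.
Ring order: all benzene rings and rings A/C are bought. The cyclohexene is the only ring formed (step 7), and the flavonol is completed by the C–H/C–H union (step 11).

Key step: step 11

Locants: cyclohexene C1 (methyl-bearing) to C6. Flavonol O1, C2 to C8a with ring A (benzo), ring C (pyranone) and ring B (C1' on C2, C3' on cyclohexene C3).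
Assumption: the VANOL enantiomer taken is whichever delivers the (3R,4R,5S) series; the sense of induction has to be confirmed, and both enantiomers of the ligand are equally available.

Step 1
Reactants: 1 2,4-dihydroxyacetophenone
Product: 2 4-acetyl-3-hydroxyphenyl acetate
Conditions: Ac2O (1.0 equiv), Et3N, CH2Cl2, 0 °C
Reagents that add atoms: acetic anhydride, CC(=O)OC(C)=O
Why: Chemoselective O-acylation, because the 2-OH is tied up in a hydrogen bond to the ketone and one equivalent of anhydride should acetylate only the 4-OH.

Step 2
Reactants: 3 2,4-dihydroxybenzaldehyde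
Product: 4 2,4-diacetoxybenzaldehyde
Conditions: Ac2O (2.3 equiv), Et3N, DMAP (cat.), CH2Cl2, 0 °C to rt
Reagents that add atoms: acetic anhydride, CC(=O)OC(C)=O
Why: Exhaustive DMAP-catalysed O-acylation of both phenols, to which the aldehyde is inert.

Step 3
Reactants: 2 4-acetyl-3-hydroxyphenyl acetate; 4 2,4-diacetoxybenzaldehyde
Product: 5 (E)-2'-hydroxy-2,4,4'-triacetoxychalcone
Conditions: BF3·OEt2, 1,4-dioxane, rt; aq work-up
Reagents that add atoms: none
Why: Claisen–Schmidt condensation run under BF3 (boron chelate of the o-hydroxyacetophenone as enol component) instead of hydroxide, so that the three aryl acetates survive and the conjugated E-alkene results as the thermodynamic dehydration product.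

Step 4
Reactants: 6 2-iodoresorcinol
Product: 7 2-iodo-1,3-bis(methoxymethoxy)benzene
Conditions: NaH (2.4 equiv), MOMCl (2.4 equiv), DMF, 0 °C
Reagents that add atoms: chloromethyl methyl ether, COCCl
Why: Williamson-type O-alkylation of the bis-phenoxide; the MOM ethers keep ring B electron-rich for step 11 and tolerate Pd(0) and the borate of step 7.

Step 5
Reactants: 8 2-methylbut-1-en-3-yne
Product: 9 (E)-(3-methylbuta-1,3-dienyl)boronic acid pinacol ester
Conditions: HBpin, Cp2ZrHCl (10 mol %), Et3N (10 mol %), CH2Cl2, sealed vessel, rt
Reagents that add atoms: pinacolborane, [H]B1OC(C)(C)C(C)(C)O1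
Why: Zirconocene-catalysed syn-hydroboration of the terminal alkyne puts boron at the terminus and sets the E-alkene, the 1,1-disubstituted alkene of the enyne being much less reactive.

Step 6
Reactants: 7 2-iodo-1,3-bis(methoxymethoxy)benzene; 9 (E)-(3-methylbuta-1,3-dienyl)boronic acid pinacol ester
Product: 10 (E)-1,3-bis(methoxymethoxy)-2-(3-methylbuta-1,3-dienyl)benzene
Conditions: Pd(OAc)2 (3 mol %), SPhos (6 mol %), K3PO4, THF/H2O, 50 °C
Reagents that add atoms: none
Why: Suzuki–Miyaura coupling with a bulky biarylphosphine to overcome the two ortho substituents, with retention of the E-geometry of the alkenylboronate.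

Step 7
Reactants: 5 (E)-2'-hydroxy-2,4,4'-triacetoxychalcone; 10 (E)-1,3-bis(methoxymethoxy)-2-(3-methylbuta-1,3-dienyl)benzene
Product: 11 (3R,4R,5S)-all-trans cycloadduct (C1 methyl, C3 2,6-bis(methoxymethoxy)phenyl, C4 4-acetoxy-2-hydroxybenzoyl, C5 2,4-diacetoxyphenyl)
Conditions: preformed VANOL/B(OPh)3 borate (20 mol %, the antipode that gives (3R,4R,5S)-11), 4 Å MS, PhCF3, 25 °C
Reagents that add atoms: none
Why: Chiral borate-promoted Diels–Alder reaction of 2'-hydroxychalcones, in which the chalcone binds boron through phenolate and carbonyl oxygen and the vaulted biaryl blocks one enone face (absolute sense 3R,4R,5S) while forcing the 2,6-disubstituted aryl of the diene into the exo orientation (C3/C4 trans), the E-alkene giving C4/C5 trans and the larger HOMO coefficient at the diene CH2 terminus giving the C6–C5/C3–C4 regiochemistry.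

Step 8
Reactants: 12 7-hydroxychromone
Product: 13 7-acetoxychromone
Conditions: Ac2O, Et3N, DMAP (cat.), CH2Cl2, 0 °C to rt
Reagents that add atoms: acetic anhydride, CC(=O)OC(C)=O
Why: O-acylation of the single phenol shields ring A from the oxidants of steps 9 and 11.

Step 9
Reactants: 13 7-acetoxychromone
Product: 15 7-acetoxy-3-hydroxychromone, via 2,3-epoxychromanone 14 (not isolated)
Conditions: DMDO (acetone solution, excess), CH2Cl2, 0 °C to rt; evaporate; p-TsOH (cat.), CH2Cl2, rt
Reagents that add atoms: dimethyldioxirane, CC1(C)OO1
Why: Neutral dioxirane epoxidation of the C2=C3 bond followed by acid-catalysed epoxide-to-enol isomerisation (C2–O opening to the oxocarbenium ion, loss of H-3), conditions under which the aryl acetate survives.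

Step 10
Reactants: 15 7-acetoxy-3-hydroxychromone
Product: 16 7-acetoxy-3-(trimethylsilyloxy)chromone
Conditions: TMSCl, Et3N, THF, 0 °C to rt; filter, evaporate
Reagents that add atoms: chlorotrimethylsilane, C[Si](C)(C)Cl
Why: O-silylation of the enolic 3-OH gives the silyl enol ether needed for clean ligand exchange at iodine(III), the aryl acetate being inert.

Step 11
Reactants: 16 7-acetoxy-3-(trimethylsilyloxy)chromone; 11 (3R,4R,5S)-all-trans cycloadduct
Product: 19 (3R,4R,5S)-tetraacetate bis-MOM ether of the target (free 3-OH and chelated 2-OH), via iodine(III) enolonium 17 (not isolated), via chromane-3,4-dione tautomer 18 (not isolated)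
Conditions: PhI(OAc)2 (1.4 equiv), BF3·OEt2 (3 equiv), CH2Cl2, −78 °C, 16 (1.5 equiv) added dropwise, 10 min; then 11 (1.0 equiv), −78 to −30 °C; aq NaHCO3
Reagents that add atoms: none
Why: Proposed new method: silyl-to-iodine ligand exchange of 16 at BF3-activated PhI(OAc)2 gives the O-bound enolonium 17, in which departure of PhI turns the O3–C3=C2 enol of ring C into an α-keto oxocarbenium ion at C2 (also stabilised by O1); C1' of ring B of 11 attacks C2 in an SN2'-type Friedel–Crafts step, and loss of the arenium proton and enolisation of dione 18 restore ring B and the pyranone and set free the 3-OH. The closest known reaction types are the metal-free α-arylation of ketones by electron-rich arenes via enolonium species made from silyl enol ethers and iodine(III), and the iodine(III) oxidation of flavonols in alcohols, which places the external nucleophile on C2; the enol of a 2-unsubstituted 3-hydroxychromone has not been used as the umpoled partner of an arene. No ring is closed and no lasting stereocentre is formed, since C2 of 18 is planarised on enolisation and C3, C4 and C5 are untouched under base-free conditions at or below −30 °C. The step needs ring selectivity, which is secured electronically: ring B carries two alkoxy donors that converge on C1', whereas the other two benzene rings of 11 are damped by acetoxy and acyl groups. Position selectivity follows from the local symmetry of ring B (its two ortho/para C–H carbons are interchanged by rotation about C3–C3', the third C–H is meta to both oxygens), and O-attack or oxidation of 11 is avoided because ring B has no free OH, the only free OH is the chelated acyl-deactivated one, and all iodine(III) is bound to the chromone before 11 is added. A second arylation is blocked by the electron-poor chromonyl group installed by the first, and the hindered trisubstituted alkene is a much weaker π-nucleophile than the dialkoxyarene.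

Step 12
Reactants: 19 (3R,4R,5S)-tetraacetate bis-MOM ether of the target
Product: 20 target CNP0190989.1
Conditions: HCl in MeOH (1.25 M), argon, 0 to 35 °C
Reagents that add atoms: none
Why: Acid-catalysed transesterification of the four aryl acetates and acetal exchange of the two MOM ethers in one solvolysis, in which no stereocentre is touched and C4, the only epimerisable one, already has the thermodynamically preferred all-equatorial arrangement.

Compound list
1 | 2,4-dihydroxyacetophenone | CC(=O)c1ccc(O)cc1O | starting material
2 | 4-acetyl-3-hydroxyphenyl acetate | CC(=O)c1ccc(OC(C)=O)cc1O | intermediate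
3 | 2,4-dihydroxybenzaldehyde | O=Cc1ccc(O)cc1O | starting material
4 | 2,4-diacetoxybenzaldehyde | CC(=O)Oc1ccc(C=O)c(OC(C)=O)c1 | intermediate
5 | (E)-2'-hydroxy-2,4,4'-triacetoxychalcone | CC(=O)Oc1ccc(C(=O)/C=C/c2ccc(OC(C)=O)cc2OC(C)=O)c(O)c1 | intermediate
6 | 2-iodoresorcinol | Oc1cccc(O)c1I | starting material
7 | 2-iodo-1,3-bis(methoxymethoxy)benzene | COCOc1cccc(OCOC)c1I | intermediate
8 | 2-methylbut-1-en-3-yne | C#CC(C)=C | starting material
9 | (E)-(3-methylbuta-1,3-dienyl)boronic acid pinacol ester | CC(=C)/C=C/B1OC(C)(C)C(C)(C)O1 | intermediate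
10 | (E)-1,3-bis(methoxymethoxy)-2-(3-methylbuta-1,3-dienyl)benzene | COCOc1cccc(OCOC)c1/C=C/C(C)=C | intermediate
11 | (3R,4R,5S)-all-trans cycloadduct | CC1=C[C@@H](c2c(OCOC)cccc2OCOC)[C@H](C(=O)c2ccc(OC(C)=O)cc2O)[C@@H](c2ccc(OC(C)=O)cc2OC(C)=O)C1 | intermediate
12 | 7-hydroxychromone | O=c1ccoc2cc(O)ccc12 | starting material
13 | 7-acetoxychromone | CC(=O)Oc1ccc2c(=O)ccoc2c1 | intermediate
14 | rac-7-acetoxy-2,3-epoxychroman-4-one (cis-fused, not isolated) | CC(=O)Oc1ccc2c(c1)OC1OC1C2=O | intermediate
15 | 7-acetoxy-3-hydroxychromone | CC(=O)Oc1ccc2c(=O)c(O)coc2c1 | intermediate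
16 | 7-acetoxy-3-(trimethylsilyloxy)chromone | CC(=O)Oc1ccc2c(=O)c(O[Si](C)(C)C)coc2c1 | intermediate
17 | 7-acetoxy-3-[acetoxy(phenyl)-λ3-iodanyloxy]chromone, BF3-activated enolonium (not isolated) | CC(=O)Oc1ccc2c(=O)c(OI(OC(C)=O)c3ccccc3)coc2c1 | intermediate
18 | 2-aryl-2H-chromane-3,4-dione tautomer of 19, C2 unassigned (not isolated) | CC1=C[C@@H](c2c(OCOC)ccc(C3Oc4cc(OC(C)=O)ccc4C(=O)C3=O)c2OCOC)[C@H](C(=O)c2ccc(OC(C)=O)cc2O)[C@@H](c2ccc(OC(C)=O)cc2OC(C)=O)C1 | intermediate
19 | (3R,4R,5S)-tetraacetate bis-MOM ether of the target | CC1=C[C@@H](c2c(OCOC)ccc(-c3oc4cc(OC(C)=O)ccc4c(=O)c3O)c2OCOC)[C@H](C(=O)c2ccc(OC(C)=O)cc2O)[C@@H](c2ccc(OC(C)=O)cc2OC(C)=O)C1 | intermediate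
20 | CNP0190989.1, (3R,4R,5S) | CC1=C[C@@H](c2c(O)ccc(-c3oc4cc(O)ccc4c(=O)c3O)c2O)[C@H](C(=O)c2ccc(O)cc2O)[C@@H](c2ccc(O)cc2O)C1 | target

Total step count: 12
Longest linear sequence: 5 steps (for example 6 → 7 → 10 → 11 → 19 → 20; the branches from 1 and from 12 are equally long)

Steps most likely to fail

1. Step 11 (Proposed new method).
- What may go wrong: the enolonium may collapse by acetate transfer to C2, or by self-coupling with unreacted silyl enol ether, before the hindered arene attacks. The trisubstituted alkene may attack instead of ring B, or the chelated phenol may exchange at iodine.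
- Fallback (known chemistry, cross-coupling instead of the C–H/C–H union), setting out from 7 and coming back at 19: NBS in MeCN should brominate 7 at one of its two equivalent ortho/para positions to 1-bromo-3-iodo-2,4-bis(methoxymethoxy)benzene F1. Iodide-selective Suzuki–Miyaura coupling with 9 gives (E)-1-bromo-2,4-bis(methoxymethoxy)-3-(3-methylbuta-1,3-dienyl)benzene F2. The borate-promoted Diels–Alder reaction of step 7 with 5 gives the ring-B bromide of the cycloadduct F3. Zincation of 16 at C2, the only C–H of ring C, with TMPZnCl·LiCl gives the chromon-2-ylzinc chloride F4. Negishi coupling of F3 with an excess of F4 (one equivalent is lost to the chelated phenol) under Pd/SPhos gives the 3-O-trimethylsilyl ether of the coupled flavonol F5, which is desilylated by the citric acid work-up to 19.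

2. Step 7.
- What may go wrong: exo/endo or facial discrimination may be insufficient, or the borate may be inhibited by the product and by the MOM oxygens.

3. Step 12.
- What may go wrong: a liberated ring-B phenol may add to the trisubstituted alkene under acid, or the solvolysis may stay incomplete.
- Fallback (two orthogonal stages without protic acid), setting out from 19 and coming back at 20: K2CO3 in MeOH at 0 °C under argon removes the four acetates and gives the 2',4'-bis(methoxymethyl) ether of the target F6. ZnBr2 and n-PrSH in CH2Cl2 at 0 °C then cleave the two MOM ethers by thiol capture of the oxocarbenium ion and give 20.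

Further compounds
F1 | step 11 | 1-bromo-3-iodo-2,4-bis(methoxymethoxy)benzene | COCOc1ccc(Br)c(OCOC)c1I
F2 | step 11 | (E)-1-bromo-2,4-bis(methoxymethoxy)-3-(3-methylbuta-1,3-dienyl)benzene | COCOc1ccc(Br)c(OCOC)c1/C=C/C(C)=C
F3 | step 11 | ring-B bromide of the cycloadduct | CC1=C[C@@H](c2c(OCOC)ccc(Br)c2OCOC)[C@H](C(=O)c2ccc(OC(C)=O)cc2O)[C@@H](c2ccc(OC(C)=O)cc2OC(C)=O)C1
F4 | step 11 | chromon-2-ylzinc chloride (7-acetoxy-3-trimethylsilyloxy) | CC(=O)Oc1ccc2c(=O)c(O[Si](C)(C)C)c([Zn]Cl)oc2c1
F5 | step 11 | 3-O-trimethylsilyl ether of the coupled flavonol | CC1=C[C@@H](c2c(OCOC)ccc(-c3oc4cc(OC(C)=O)ccc4c(=O)c3O[Si](C)(C)C)c2OCOC)[C@H](C(=O)c2ccc(OC(C)=O)cc2O)[C@@H](c2ccc(OC(C)=O)cc2OC(C)=O)C1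
F6 | step 12 | 2',4'-bis(methoxymethyl) ether of the target | CC1=C[C@@H](c2c(OCOC)ccc(-c3oc4cc(O)ccc4c(=O)c3O)c2OCOC)[C@H](C(=O)c2ccc(O)cc2O)[C@@H](c2ccc(O)cc2O)C1
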